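The pyrrole ring carries only hydrogen at C3 and C4, which sit between the formyl-bearing C2 and the nonadecyl-bearing C5; the C3–C4 bond is therefore a bond between the methyl carbons of two methyl ketones. The plan is to hold the kinetic enolates of henicosan-2-one and 1,1-dimethoxypropan-2-one on one di(propan-2-yl)silicon atom and to oxidise this bis-enol ether with (NH4)2Ce(NO3)6. In one operation the two enol CH2 termini are joined to give the 1,4-diketone with the aldehyde carbon already present as an α-keto acetal. Paal–Knorr closure with ammonia and hydrolysis of the acetal in the same flask then give the target.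

Key step: step 3

Remark: the target is achiral and has no stereogenic double bond, so no step has to control configuration; all organolithium and enolate steps are run under argon in dried solvents, with LiN(iPr)2 used as purchased solution.

Step 1
Reactants: 1 icosanoic acid
Product: 2 henicosan-2-one
Conditions: MeLi (2.3 equiv), THF, 0 °C → rt; reaction mixture added to cold 1 M aq HCl
Reagents that add atoms: methyllithium, C[Li]
Why: The first equivalent of MeLi forms the lithium carboxylate and the second adds to it to give a dilithium gem-diolate that releases the methyl ketone only on the inverse acidic quench (ketone synthesis from a carboxylic acid and an organolithium), so the ketone should never meet unreacted MeLi.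

Step 2
Reactants: 2 henicosan-2-one; 3 dichlorodi(propan-2-yl)silane; 4 1,1-dimethoxypropan-2-one
Product: 8 [(3,3-dimethoxyprop-1-en-2-yl)oxy](henicos-1-en-2-yloxy)di(propan-2-yl)silane, via lithium henicos-1-en-2-olate 5 (not isolated), via chlorosilyl enol ether 6 (not isolated), via lithium 3,3-dimethoxyprop-1-en-2-olate 7 (not isolated)
Conditions: (a) 2 (dilute THF solution) added to LiN(iPr)2 (1.05 equiv), THF, −78 °C; cannulated into 3 (1.05 equiv), THF, −78 → 0 °C; (b) 4, LiN(iPr)2 (1.1 equiv), THF, −78 °C, added to (a) at −78 °C → rt; pentane, cold aq NaHCO3 wash; filtration through Et3N-deactivated silica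
Reagents that add atoms: dichlorodi(propan-2-yl)silane (compound 3), CC(C)[Si](Cl)(Cl)C(C)C
Why: Kinetic enolate formation with the hindered amide base at −78 °C removes a methyl proton of each ketone, and two successive O-silylations (silyl enol ether formation) on the dichlorosilane give the mixed bis-enol ether, the first substitution stopping at the monochloride because the di(propan-2-yl)silicon centre is hindered and cold and the second being driven by warming with the other enolate.

Step 3
Reactants: 8 [(3,3-dimethoxyprop-1-en-2-yl)oxy](henicos-1-en-2-yloxy)di(propan-2-yl)silane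
Product: 9 1,1-dimethoxytetracosane-2,5-dione
Conditions: (NH4)2Ce(NO3)6 (2.2 equiv), NaHCO3 (4.4 equiv), MeCN/EtCN (8 added in a little CH2Cl2), −20 → −10 °C; aq NaHCO3 work-up
Reagents that add atoms: none
Why: Tetravalent cerium takes one electron from the more electron-rich, alkyl-substituted enol ether to give a radical cation whose terminal carbon is attacked by the CH2 terminus of the second enol ether held on the same silicon atom; a second one-electron oxidation (each oxidant ending as trivalent cerium) and loss of the silyl unit on work-up should release the 1,4-diketone. The closest known reaction type is the oxidative cross-coupling of unsymmetrical dialkylsilyl bis-enol ethers with (NH4)2Ce(NO3)6, the tethered form of the oxidative coupling of silyl enol ethers. No ring of the product is closed: the seven-membered dioxasilacycle through which the two carbons meet is only a transient arrangement that falls apart with the tether. No stereocentre arises, since both joined carbons end as CH2 groups. The step needs cross-coupling over homo-coupling, secured by the tether that carries exactly one enol ether of each ketone, and bond formation at the former methyl carbons, fixed beforehand by the position of the two enol double bonds. The acetal should survive because an α-keto acetal is inductively deactivated towards ionisation and the NaHCO3 buffer removes the nitric acid that the oxidation liberates.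

Step 4
Reactants: 9 1,1-dimethoxytetracosane-2,5-dione
Product: 11 target aldehyde 5-nonadecyl-1H-pyrrole-2-carbaldehyde, via 2-(dimethoxymethyl)-5-nonadecyl-1H-pyrrole 10 (not isolated)
Conditions: NH4OAc (10 equiv), MeOH/THF, 50 °C; then THF/H2O/AcOH, rt
Reagents that add atoms: ammonium acetate, CC(=O)[O-].[NH4+]; water, O
Why: In the Paal–Knorr pyrrole synthesis ammonia condenses with both carbonyls of the 1,4-diketone and two dehydrations aromatise the ring, after which the acetal, now on an electron-rich pyrrole instead of next to a ketone, ionises readily and should be hydrolysed by the aqueous acid (acetal hydrolysis) to the conjugated aldehyde without isolation of the labile intermediate.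

Compound list
1 | icosanoic acid | CCCCCCCCCCCCCCCCCCCC(=O)O | starting material
2 | henicosan-2-one | CCCCCCCCCCCCCCCCCCCC(C)=O | intermediate
3 | dichlorodi(propan-2-yl)silane | CC(C)[Si](Cl)(Cl)C(C)C | starting material
4 | 1,1-dimethoxypropan-2-one | CC(=O)C(OC)OC | starting material
5 | lithium henicos-1-en-2-olate (kinetic enolate of 2, formed in the flask) | [Li+].[O-]C(=C)CCCCCCCCCCCCCCCCCCC | intermediate
6 | chloro(henicos-1-en-2-yloxy)di(propan-2-yl)silane (chlorosilyl enol ether, formed in the flask) | CCCCCCCCCCCCCCCCCCCC(=C)O[Si](Cl)(C(C)C)C(C)C | intermediate
7 | lithium 3,3-dimethoxyprop-1-en-2-olate (kinetic enolate of 4, formed in the flask) | [Li+].[O-]C(=C)C(OC)OC | intermediate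
8 | [(3,3-dimethoxyprop-1-en-2-yl)oxy](henicos-1-en-2-yloxy)di(propan-2-yl)silane | CCCCCCCCCCCCCCCCCCCC(=C)O[Si](C(C)C)(C(C)C)OC(=C)C(OC)OC | intermediate
9 | 1,1-dimethoxytetracosane-2,5-dione | CCCCCCCCCCCCCCCCCCCC(=O)CCC(=O)C(OC)OC | intermediate
10 | 2-(dimethoxymethyl)-5-nonadecyl-1H-pyrrole (formed in the flask) | CCCCCCCCCCCCCCCCCCCc1ccc(C(OC)OC)[nH]1 | intermediate
11 | 5-nonadecyl-1H-pyrrole-2-carbaldehyde | CCCCCCCCCCCCCCCCCCCc1ccc(C=O)[nH]1 | target

Total step count: 4. Longest linear sequence: 4 steps (1 → 2 → 8 → 9 → 11).

Steps most likely to fail

Step 3 (key step). The radical cation may be intercepted by nitrate or lose silicon before the second enol ether attacks, so that desilylation back to the two methyl ketones or α-oxygenation outruns carbon–carbon bond formation. Cerium-induced cleavage of the acetal is a further drain. The fallback is a polar union of an enolate with an α-halo ketone; it sets out from 2 and comes back at 9.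
- Kinetic enolisation of 2 (LiN(iPr)2, THF, −78 °C) with Me3SiCl trapping should give trimethyl(henicos-1-en-2-yloxy)silane F1.
- N-Bromosuccinimide (THF, −78 → 0 °C) should convert this regiospecifically into 1-bromohenicosan-2-one F2.
- C-Alkylation of the sodium enolate of purchased methyl 4,4-dimethoxy-3-oxobutanoate (NaH, THF, 0 °C → rt) with F2 should give racemic methyl 2-(2,2-dimethoxyacetyl)-4-oxotricosanoate F3.
- Krapcho dealkoxycarbonylation (LiCl, wet DMSO, 120 °C) should then deliver 9.

Step 2. Double displacement at silicon during the first silylation would give symmetrical bis-enol ethers that later homo-couple. Proton exchange with unreacted ketone could move the enolate of 2 to the internal position, and the Si–O bonds could hydrolyse on isolation. The fallback avoids silicon and enolates of 2 altogether by conjugate addition of a nitronate acyl-anion equivalent followed by a Nef reaction; it sets out from 1 and comes back at 9.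
- Activation of 1 with 1,1'-carbonyldiimidazole and MeNHOMe·HCl (CH2Cl2, rt) should give the Weinreb amide N-methoxy-N-methylicosanamide F4.
- CH2=CHMgBr (THF, 0 °C, quench into cold aq HCl to keep the liberated amine from adding back) should give docos-1-en-3-one F5.
- Michael addition of 1,1-dimethoxy-2-nitroethane (DBU cat., MeCN, rt) should give racemic 1,1-dimethoxy-2-nitrotetracosan-5-one F6.
- A basic oxidative Nef reaction (NaOMe, MeOH; O3, −78 °C; Me2S), which leaves the acetal untouched, should convert the nitro-bearing carbon into the ketone of 9.

Step 4. The pyrrolyl acetal may ionise to an azafulvenium ion that is attacked by a second pyrrole (oligomerisation) before water intercepts it, and cyclisation at the hindered acetal-bearing carbonyl may be slow. The fallback introduces the formyl group only after the ring is made; it sets out from 1 and comes back at 11.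
- (COCl)2 with catalytic DMF (CH2Cl2) should give icosanoyl chloride F7.
- Acylation of [2-(1,3-dioxolan-2-yl)ethyl]magnesium bromide with F7 under Fe(acac)3 catalysis (THF, −78 °C) should give 1-(1,3-dioxolan-2-yl)docosan-3-one F8.
- NH4OAc in AcOH/H2O at 80 °C should unmask the aldehyde and close the ring in a Paal–Knorr reaction to 2-nonadecyl-1H-pyrrole F9.
- Vilsmeier–Haack formylation (POCl3, DMF, ClCH2CH2Cl, 0 °C → rt; aq NaOAc, 60 °C) at the free α-position should give 11.

Further compounds
F1 | step 3 | trimethyl(henicos-1-en-2-yloxy)silane | CCCCCCCCCCCCCCCCCCCC(=C)O[Si](C)(C)C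
F2 | step 3 | 1-bromohenicosan-2-one | CCCCCCCCCCCCCCCCCCCC(=O)CBr
F3 | step 3 | methyl 2-(2,2-dimethoxyacetyl)-4-oxotricosanoate (racemic) | COC(=O)C(CC(=O)CCCCCCCCCCCCCCCCCCC)C(=O)C(OC)OC
F4 | step 2 | N-methoxy-N-methylicosanamide | CCCCCCCCCCCCCCCCCCCC(=O)N(C)OC
F5 | step 2 | docos-1-en-3-one | CCCCCCCCCCCCCCCCCCCC(=O)C=C
F6 | step 2 | 1,1-dimethoxy-2-nitrotetracosan-5-one (racemic) | CCCCCCCCCCCCCCCCCCCC(=O)CCC(C(OC)OC)[N+](=O)[O-]
F7 | step 4 | icosanoyl chloride | CCCCCCCCCCCCCCCCCCCC(Cl)=O
F8 | step 4 | 1-(1,3-dioxolan-2-yl)docosan-3-one | CCCCCCCCCCCCCCCCCCCC(=O)CCC1OCCO1
F9 | step 4 | 2-nonadecyl-1H-pyrrole | CCCCCCCCCCCCCCCCCCCc1ccc[nH]1
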